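**Plan**

- Retrosynthesis: remove the 1',5'-epoxide and the C1 hydroxyl (C2=C3 back to C1=C2), then cut C5–C13' and C3–C11' of the cyclohexene. This retro-Diels–Alder gives two molecules of 8-epi-xanthatin.
- In the monomer, cut C1–C2 (Heck), the lactone from the isopropenyl group, then C1–C5 and C5–C6. The seven-membered ring (C1, C5, C6, C7, C8, C9, C10) has ketone-level C1 between CH2-5 and CHMe-10, so it is the carvone ring (C1, C6, C7, C8, C9, C10) with one carbon, C5, inserted next to the carbonyl.
- Forward: carvone ring → cycloheptanone (ring expansion) → enol triflate → cis-fused methylene lactone → dienone (monomer) → [4+2] dimerisation closing the cyclohexene and the spiro centre → C1 hydroxylation → epoxidation.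
- Stereochemistry: C7/C7' from (R)-carvone; C8/C8' by anti photooxygenation, then Mitsunobu inversion; C10/C10' by kinetic protonation; C5 and C11' by the endo Diels–Alder; C1 by axial oxygen uptake; C1'/C5' by β-face epoxidation.

Key step: step 6

Remark: both halves have the 8-epi-xanthatin configuration (C7 R, C8 R, C10 S), so one monomer serves twice. Xanthane locants are used throughout (primes = lower, dienophile-derived half; carvone C1–C6 = C1, C10, C9, C8, C7, C6), and β is the ring face carrying the C7–C11 bond.

**Route**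

Step 1
Reactants: 1 (R)-carvone
Product: 2 through-conjugated trimethylsilyl dienol ether of carvone [(5S)-trimethyl{[2-methyl-5-(prop-1-en-2-yl)cyclohexa-1,3-dien-1-yl]oxy}silane; C7 unchanged]
Conditions: MeMgBr, FeCl3 (3 mol %), Et2O, −20 °C; then Me3SiCl, Et3N, DMPU, −20 °C → rt
Reagents that add atoms: chlorotrimethylsilane C[Si](C)(C)Cl
Why: Iron-catalysed γ-deprotonation of the enone by the Grignard reagent gives the through-conjugated magnesium dienolate (not the kinetic C6 enolate), and O-silylation then gives the 1-silyloxy-1,3-diene without touching C7.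

Step 2
Reactants: 2 through-conjugated trimethylsilyl dienol ether
Product: 5 trans-4-hydroxycarvone [(4S,5R)-4-hydroxy-2-methyl-5-(prop-1-en-2-yl)cyclohex-2-en-1-one], via silyloxy endoperoxide 3 (not isolated), via trans-4-hydroperoxycarvone 4 (not isolated)
Conditions: O2, visible light, tetraphenylporphyrin (cat.), CH2Cl2, −78 °C; MeOH, −78 → 0 °C; then PPh3, 0 °C
Reagents that add atoms: dioxygen O=O
Why: Singlet oxygen adds [4+2] across C1/C8 of the s-cis dienol ether on the face anti to the neighbouring isopropenyl group (C8–O trans to C7), methanolysis of the silyl ketal opens the endoperoxide to the γ-hydroperoxy enone, and PPh3 reduces it to the alcohol; the isolated 1,1-disubstituted alkene is far less reactive towards singlet oxygen.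

Step 3
Reactants: 5 trans-4-hydroxycarvone
Product: 7 cis-4-hydroxycarvone [(4R,5R)-4-hydroxy-2-methyl-5-(prop-1-en-2-yl)cyclohex-2-en-1-one], via cis 4-nitrobenzoate 6 (not isolated)
Conditions: PPh3, diisopropyl azodicarboxylate, 4-O2NC6H4CO2H, THF, 0 °C → rt; then K2CO3, MeOH, 0 °C
Reagents that add atoms: 4-nitrobenzoic acid O=C(O)c1ccc(cc1)[N+](=O)[O-]
Why: Mitsunobu inversion of a hindered secondary allylic alcohol (SN2 of the carboxylate on the oxyphosphonium salt) followed by methanolysis sets C8 as R, cis to the C7 substituent as required for the cis-fused lactone.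

Step 4
Reactants: 7 cis-4-hydroxycarvone
Product: 8 cis-4-silyloxycarvone [(4R,5R)-4-[(tert-butyldimethylsilyl)oxy]-2-methyl-5-(prop-1-en-2-yl)cyclohex-2-en-1-one]
Conditions: t-BuMe2SiCl, imidazole, DMF, rt
Reagents that add atoms: tert-butyldimethylsilyl chloride CC(C)(C)[Si](C)(C)Cl
Why: Standard silylation of a secondary alcohol gives an ether that should survive hydride, Lewis acid, strong base and the selenium oxidation that follow.

Step 5
Reactants: 8 cis-4-silyloxycarvone
Product: 10 (2S,4R,5R)-4-[(tert-butyldimethylsilyl)oxy]-2-methyl-5-(prop-1-en-2-yl)cyclohexan-1-one, via lithium enolate 9 (not isolated)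
Conditions: LiBH(s-Bu)3, THF, −78 °C; then 2,6-di-tert-butyl-4-methylphenol, THF, −78 °C; pH 7 buffer
Reagents that add atoms: none
Why: Conjugate hydride reduction by the hindered borohydride (the 1,4-mode known for carvone) gives enolate 9, and kinetic protonation by the bulky phenol should occur on the α-face, away from the C8 silyloxy group (1,3 to C10) and the C7 isopropenyl group on the β-face (axial protonation of the half-chair with equatorial OTBS); this sets C10 (S) with the methyl cis to both, as the less stable epimer, so 10 is kept away from base.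

Step 6
Reactants: 10 (2S,4R,5R)-4-[(tert-butyldimethylsilyl)oxy]-2-methyl-5-(prop-1-en-2-yl)cyclohexan-1-one; 11 trimethylsilyldiazomethane
Product: 13 (2S,4R,5R)-4-[(tert-butyldimethylsilyl)oxy]-2-methyl-5-(prop-1-en-2-yl)cycloheptan-1-one, via α-silyl ketone 12 (not isolated)
Conditions: Me3SiCHN2 (in hexanes), BF3·OEt2, CH2Cl2, −78 → −30 °C; then 1 M HCl, THF, 0 °C
Reagents that add atoms: trimethylsilyldiazomethane C[Si](C)(C)C=[N+]=[N-]
Why: The BF3-activated C1 carbonyl is attacked by the diazo carbon to give a β-oxido diazonium ion, and C6 then shifts to that carbon with loss of N2, forming C1–C5 and C5–C6 and the α-silyl ketone 12. The closest known reaction is the Lewis-acid-promoted Tiffeneau–Demjanov-type homologation of cyclohexanones with trimethylsilyldiazomethane. The seven-membered ring arises by insertion (a 1,2-alkyl shift that enlarges the six-membered ring), not by cyclisation, so no medium-ring closure has to be paid for. No new stereocentre remains, because the C5–Si centre of 12 becomes CH2 on acidic protodesilylation, which runs through the C1–C5 enol and so leaves C10 untouched, as do C7 and C8, which are remote. The selectivity needed is migration of the C6 methylene over the C10 methine, which the bulky silyl-bearing diazo carbon secures by adding with its silyl group away from the branched α-carbon and placing the less substituted C1–C6 bond anti to the departing N2. The silyl group in 12 also blocks a second homologation, and the new C5 methylene is the less substituted α-position needed for step 7.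

Step 7
Reactants: 13 (2S,4R,5R)-4-[(tert-butyldimethylsilyl)oxy]-2-methyl-5-(prop-1-en-2-yl)cycloheptan-1-one
Product: 15 enol triflate [(4R,5R,7S)-5-[(tert-butyldimethylsilyl)oxy]-7-methyl-4-(prop-1-en-2-yl)cyclohept-1-en-1-yl trifluoromethanesulfonate; C1=C5], via potassium enolate 14 (not isolated)
Conditions: KN(SiMe3)2, THF, −78 °C; then N-(5-chloropyridin-2-yl)-N-(trifluoromethylsulfonyl)trifluoromethanesulfonamide, −78 °C
Reagents that add atoms: N-(5-chloropyridin-2-yl)bis(trifluoromethanesulfon)imide O=S(=O)(N(c1ccc(Cl)cn1)S(=O)(=O)C(F)(F)F)C(F)(F)F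
Why: Kinetic deprotonation by the hindered amide base takes the methylene C5 rather than the methine C10, and fast O-triflation at −78 °C fixes the C1=C5 double bond and ends the lability of C10.

Step 8
Reactants: 15 enol triflate
Product: 16 allylic alcohol [(4R,5R,7S)-5-[(tert-butyldimethylsilyl)oxy]-4-(3-hydroxyprop-1-en-2-yl)-7-methylcyclohept-1-en-1-yl trifluoromethanesulfonate]
Conditions: SeO2 (0.5 equiv), t-BuOOH, CH2Cl2, rt
Reagents that add atoms: selenium dioxide O=[Se]=O (oxygen carrier); tert-butyl hydroperoxide CC(C)(C)OO (terminal oxidant)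
Why: Selenium dioxide allylic oxidation (ene reaction, then [2,3]-shift) hydroxylates the methyl of the isopropenyl group, because allylic strain keeps C7–H in the alkene plane and the electron-poor vinyl triflate does not take part in the ene step; any enal formed by over-oxidation converges in step 10.

Step 9
Reactants: 16 allylic alcohol
Product: 17 diol [(4R,5R,7S)-5-hydroxy-4-(3-hydroxyprop-1-en-2-yl)-7-methylcyclohept-1-en-1-yl trifluoromethanesulfonate]
Conditions: HF·pyridine, pyridine, THF, 0 °C → rt
Reagents that add atoms: none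
Why: Buffered fluoride desilylation frees the C8 hydroxyl under conditions the vinyl triflate tolerates.

Step 10
Reactants: 17 diol
Product: 20 lactone triflate [(3aR,7S,8aR)-7-methyl-3-methylidene-2-oxo-3,3a,4,7,8,8a-hexahydro-2H-cyclohepta[b]furan-6-yl trifluoromethanesulfonate], via hydroxy enal 18 (not isolated), via lactol 19 (not isolated)
Conditions: MnO2 (excess), CH2Cl2, rt
Reagents that add atoms: none
Why: MnO2 oxidises only the allylic primary alcohol, the cis C8 hydroxyl closes the enal to the five-membered lactol, and this is oxidised to the α-methylene-γ-lactone (oxidative lactonisation of a 2-methylene-1,4-diol); the cis ring fusion follows from the C7/C8 configuration already present.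

Step 11
Reactants: 20 lactone triflate; 21 methyl vinyl ketone (but-3-en-2-one)
Product: 22 8-epi-xanthatin [(3aR,7S,8aR)-7-methyl-3-methylidene-6-[(E)-3-oxobut-1-enyl]-3,3a,4,7,8,8a-hexahydro-2H-cyclohepta[b]furan-2-one]
Conditions: Pd(OAc)2 (5 mol %), PPh3 (15 mol %), Et3N, but-3-en-2-one (5 equiv), DMF, 60 °C
Reagents that add atoms: methyl vinyl ketone C=CC(C)=O
Why: Mizoroki–Heck coupling of the vinyl triflate (oxidative addition to zerovalent palladium, insertion of the enone, syn β-hydride elimination) gives the (E)-dienone; the excess of the monosubstituted enone outcompetes the 1,1-disubstituted methylene lactone as acceptor.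

Step 12
Reactants: 22 8-epi-xanthatin (two molecules)
Product: 23 Diels–Alder dimer (spiro cyclohexene with C1=C2 and H-3 cis to H-5; C5 and C11' as in 26; lower half still the dienone)
Conditions: toluene (about 2 M), 2,6-di-tert-butyl-4-methylphenol (cat.), 100 °C, sealed tube, argon
Reagents that add atoms: none
Why: In this thermal Diels–Alder dimerisation the s-cis C5=C1–C2=C3 diene of one molecule adds to the exocyclic C11'=C13' of a second, C5 (the terminus remote from the acetyl group) bonding to the unsubstituted C13' and C3 to C11', with the lactone carbonyl endo, the dienophile reacting on the convex face of its cis-fused lactone (cis to H-7') and the diene on its β-face (C5 flanked there only by H-6β, the α-face being covered by the C6–C7 bond of the chair cycloheptene); this sets C5, the spiro centre C11' and the transient C3 centre together.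

Step 13
Reactants: 23 Diels–Alder dimer
Product: 25 1β-hydroxy-2-ene dimer (C1 tertiary alcohol, C2=C3 enone, lower dienone intact), via C1 hydroperoxide 24 (not isolated)
Conditions: O2 (1 atm), Et3N, EtOAc, rt; then PPh3, 0 °C
Reagents that add atoms: dioxygen O=O
Why: Autoxidation of a β,γ-unsaturated ketone, in which the amine enolises the doubly activated C3–H and oxygen is taken up at the γ-terminus C1 (C3 is neopentylic, next to the spiro centre) on the β-face, anti to the axial C5–H, so that the new C–O bond is axial in a trans-fused 6/7 system (the sense known from the 10β-hydroperoxidation of 5(10)-en-3-one steroids); PPh3 then reduces hydroperoxide 24.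

Step 14
Reactants: 25 1β-hydroxy-2-ene dimer
Product: 26 CNP0177598.1 (target)
Conditions: 3-ClC6H4CO3H, NaHCO3, CH2Cl2, 0 °C
Reagents that add atoms: 3-chloroperoxybenzoic acid O=C(OO)c1cccc(Cl)c1
Why: Prilezhaev epoxidation, in which only the γ,δ-bond C1'=C5' of the lower dienone is electron-rich enough (C2=C3, C2'=C3' and both methylene lactones are conjugated to carbonyl groups), and the peracid should approach the β-face, which carries only the C10' methyl while the α-face is flanked by both allylic ring bonds C10'–C9' and C6'–C7'.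

**Compound list**

1 | (R)-carvone | CC1=CC[C@@H](C(C)=C)CC1=O | starting material
2 | (5S)-trimethyl{[2-methyl-5-(prop-1-en-2-yl)cyclohexa-1,3-dien-1-yl]oxy}silane | C=C(C)[C@H]1CC(O[Si](C)(C)C)=C(C)C=C1 | intermediate
3 | silyloxy endoperoxide (1-trimethylsilyloxy-2,3-dioxabicyclo[2.2.2]oct-5-ene, peroxide bridge anti to isopropenyl) | C=C(C)[C@H]1C[C@]2(O[Si](C)(C)C)OO[C@H]1C=C2C | intermediate (not isolated)
4 | (4S,5R)-4-hydroperoxy-2-methyl-5-(prop-1-en-2-yl)cyclohex-2-en-1-one | C=C(C)[C@H]1CC(=O)C(C)=C[C@@H]1OO | intermediate (not isolated)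
5 | (4S,5R)-4-hydroxy-2-methyl-5-(prop-1-en-2-yl)cyclohex-2-en-1-one (trans-4-hydroxycarvone) | C=C(C)[C@H]1CC(=O)C(C)=C[C@@H]1O | intermediate
6 | (1R,6R)-3-methyl-4-oxo-6-(prop-1-en-2-yl)cyclohex-2-en-1-yl 4-nitrobenzoate | C=C(C)[C@H]1CC(=O)C(C)=C[C@H]1OC(=O)c2ccc(cc2)[N+](=O)[O-] | intermediate (not isolated)
7 | (4R,5R)-4-hydroxy-2-methyl-5-(prop-1-en-2-yl)cyclohex-2-en-1-one (cis-4-hydroxycarvone) | C=C(C)[C@H]1CC(=O)C(C)=C[C@H]1O | intermediate
8 | (4R,5R)-4-[(tert-butyldimethylsilyl)oxy]-2-methyl-5-(prop-1-en-2-yl)cyclohex-2-en-1-one | C=C(C)[C@H]1CC(=O)C(C)=C[C@H]1O[Si](C)(C)C(C)(C)C | intermediate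
9 | lithium enolate of 10 (C1–C10 enolate) | C=C(C)[C@H]1CC([O-])=C(C)C[C@H]1O[Si](C)(C)C(C)(C)C.[Li+] | intermediate (not isolated)
10 | (2S,4R,5R)-4-[(tert-butyldimethylsilyl)oxy]-2-methyl-5-(prop-1-en-2-yl)cyclohexan-1-one | C=C(C)[C@H]1CC(=O)[C@@H](C)C[C@H]1O[Si](C)(C)C(C)(C)C | intermediate
11 | trimethylsilyldiazomethane | C[Si](C)(C)C=[N+]=[N-] | starting material
12 | α-silyl ketone (7-trimethylsilyl derivative of 13, both C5 epimers) | C=C(C)[C@H]1CC([Si](C)(C)C)C(=O)[C@@H](C)C[C@H]1O[Si](C)(C)C(C)(C)C | intermediate (not isolated)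
13 | (2S,4R,5R)-4-[(tert-butyldimethylsilyl)oxy]-2-methyl-5-(prop-1-en-2-yl)cycloheptan-1-one | C=C(C)[C@H]1CCC(=O)[C@@H](C)C[C@H]1O[Si](C)(C)C(C)(C)C | intermediate
14 | potassium C1–C5 enolate of 13 | C=C(C)[C@H]1CC=C([O-])[C@@H](C)C[C@H]1O[Si](C)(C)C(C)(C)C.[K+] | intermediate (not isolated)
15 | (4R,5R,7S)-5-[(tert-butyldimethylsilyl)oxy]-7-methyl-4-(prop-1-en-2-yl)cyclohept-1-en-1-yl trifluoromethanesulfonate | C=C(C)[C@H]1CC=C(OS(=O)(=O)C(F)(F)F)[C@@H](C)C[C@H]1O[Si](C)(C)C(C)(C)C | intermediate
16 | (4R,5R,7S)-5-[(tert-butyldimethylsilyl)oxy]-4-(3-hydroxyprop-1-en-2-yl)-7-methylcyclohept-1-en-1-yl trifluoromethanesulfonate | C=C(CO)[C@H]1CC=C(OS(=O)(=O)C(F)(F)F)[C@@H](C)C[C@H]1O[Si](C)(C)C(C)(C)C | intermediate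
17 | (4R,5R,7S)-5-hydroxy-4-(3-hydroxyprop-1-en-2-yl)-7-methylcyclohept-1-en-1-yl trifluoromethanesulfonate | C=C(CO)[C@H]1CC=C(OS(=O)(=O)C(F)(F)F)[C@@H](C)C[C@H]1O | intermediate
18 | (4R,5R,7S)-5-hydroxy-7-methyl-4-(3-oxoprop-1-en-2-yl)cyclohept-1-en-1-yl trifluoromethanesulfonate | C=C(C=O)[C@H]1CC=C(OS(=O)(=O)C(F)(F)F)[C@@H](C)C[C@H]1O | intermediate (not isolated)
19 | cis-fused lactol of 18 (both anomers) | C=C1C(O)O[C@@H]2C[C@H](C)C(OS(=O)(=O)C(F)(F)F)=CC[C@H]12 | intermediate (not isolated)
20 | (3aR,7S,8aR)-7-methyl-3-methylidene-2-oxo-3,3a,4,7,8,8a-hexahydro-2H-cyclohepta[b]furan-6-yl trifluoromethanesulfonate | C=C1C(=O)O[C@@H]2C[C@H](C)C(OS(=O)(=O)C(F)(F)F)=CC[C@H]12 | intermediate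
21 | methyl vinyl ketone (but-3-en-2-one) | C=CC(C)=O | starting material
22 | 8-epi-xanthatin | C=C1C(=O)O[C@@H]2C[C@H](C)C(/C=C/C(C)=O)=CC[C@H]12 | intermediate
23 | Diels–Alder dimer of 22 (C5–C13' and C3–C11' bonds, C1=C2, H-3 cis to H-5) | C=C1C(=O)O[C@@H]2C[C@H](C)C3=C[C@H](C(C)=O)[C@@]4(C[C@@H]3C[C@H]12)C(=O)O[C@@H]1C[C@H](C)C(/C=C/C(C)=O)=CC[C@@H]14 | intermediate
24 | 1β-hydroperoxy-2-ene dimer | C=C1C(=O)O[C@@H]2C[C@H](C)[C@@]3(OO)C=C(C(C)=O)[C@@]4(C[C@@H]3C[C@H]12)C(=O)O[C@@H]1C[C@H](C)C(/C=C/C(C)=O)=CC[C@@H]14 | intermediate (not isolated)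
25 | 1β-hydroxy-2-ene dimer | C=C1C(=O)O[C@@H]2C[C@H](C)[C@@]3(O)C=C(C(C)=O)[C@@]4(C[C@@H]3C[C@H]12)C(=O)O[C@@H]1C[C@H](C)C(/C=C/C(C)=O)=CC[C@@H]14 | intermediate
26 | CNP0177598.1 (1β-hydroxy-2-ene, 1'β,5'β-epoxide of the 8-epi-xanthatin dimer) | C=C1C(=O)O[C@@H]2C[C@H](C)[C@@]3(O)C=C(C(C)=O)[C@@]4(C[C@@H]3C[C@H]12)C(=O)O[C@@H]1C[C@H](C)[C@]2(/C=C/C(C)=O)O[C@@H]2C[C@@H]14 | target

**Step count and risks**

Total: 14 steps. Longest linear sequence: 14 steps from (R)-carvone (step 12 joins two molecules of 22).

Steps most likely to fail: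

1. Step 12. The dimerisation may suffer from competing cycloaddition modes (the dienone of a second molecule or of the product reacting again, giving isomeric dimers and oligomers) and from incomplete endo or facial control at the temperature the electron-poor diene needs. Fallback: run the union as a cross-reaction, setting out from 22 and 20. Diene 22 is heated with an excess of lactone triflate 20, which has no diene and can act only as dienophile, to give the cross-adduct with a vinyl triflate in the lower half F3. Heck coupling of F3 with 21 under the conditions of step 11 then builds the lower dienone after the union and returns to the route at 23.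

2. Step 13. Base-induced migration of the C1=C2 double bond into conjugation may outrun oxygen uptake, or oxygen may add on the α-face.

3. Step 5. Protonation of enolate 9 may show poor facial selectivity, or the kinetic C10 epimer may be lost by enolisation during work-up. Fallback from 8: 3-ClC6H4CO3H epoxidises the isopropenyl group, the only electron-rich alkene, to the oxirane of 8 F1. Hydrogenation (H2, Rh/Al2O3, EtOAc) then delivers both hydrogens to the enone from the α-face, opposite the silyloxy group and the side chain, giving the saturated epoxy ketone F2 with C10 set without an enolate. Deoxygenation of F2 with Zn, NaI and NaOAc in AcOH (iodohydrin, then reductive elimination) restores the isopropenyl group and returns to the route at 10.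

**Further compounds**

F1 | step 5 | (4R,5S)-4-[(tert-butyldimethylsilyl)oxy]-2-methyl-5-(2-methyloxiran-2-yl)cyclohex-2-en-1-one (oxirane of 8, both epimers at the oxirane carbon) | CC1(CO1)[C@H]2CC(=O)C(C)=C[C@H]2O[Si](C)(C)C(C)(C)C
F2 | step 5 | (2S,4R,5S)-4-[(tert-butyldimethylsilyl)oxy]-2-methyl-5-(2-methyloxiran-2-yl)cyclohexan-1-one (both epimers at the oxirane carbon) | CC1(CO1)[C@H]2CC(=O)[C@@H](C)C[C@H]2O[Si](C)(C)C(C)(C)C
F3 | step 12 | cross Diels–Alder adduct of 22 and 20 (upper half as in 23, lower half with the C1' vinyl triflate) | C=C1C(=O)O[C@@H]2C[C@H](C)C3=C[C@H](C(C)=O)[C@@]4(C[C@@H]3C[C@H]12)C(=O)O[C@@H]1C[C@H](C)C(OS(=O)(=O)C(F)(F)F)=CC[C@@H]14
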